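A direct plan would O-prenylate 2,4,6-trihydroxybenzaldehyde A1 at its 4-hydroxyl group to aldehyde A2.
It would then couple A2 with 4-methoxyphenylglyoxal A3 in a carbene-catalysed crossed benzoin reaction (C3–C4 bond); hydroxy-diketone A4 would close ring C through its phenol and lose water.
Its weakest steps would be two. The mono-O-prenylation would be one, since a phloroglucinol nucleus would also give bis-ethers and C-prenylated products.
The crossed benzoin coupling would be the other, since a 2,6-dihydroxybenzaldehyde would be a hindered, deactivated aldehyde that forms its Breslow intermediate reluctantly while the glyoxal self-condenses.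

The route rests on closing ring A last, onto a finished ring C. A Danheiser benzannulation joins the hetarylketene from a 6-(diazoacetyl)-2-aryl-3-alkoxy-4-pyranone to (triisopropylsilyloxy)acetylene and forms C5–C6, C7–C8 and C4a–C5 in one operation. It exploits the 1,3,5-trioxygenated ring A, whose three oxygens carry three different groups: O1 comes from the pyranone, the free 5-OH from the ketene carbonyl, and O7 arrives as the only silyl ether. The prenyl group is then placed by fluoride-triggered alkylation at that one site, so that neither a selective alkylation of a triphenol nor an acyl-anion coupling with its reversible equilibria is needed.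

Key step: step 6

Assumptions: comenic acid is taken as commercial. (Triisopropylsilyloxy)acetylene is not treated as a catalogue compound and is made in step 5. Diazomethane is used as an ethereal solution prepared beforehand from a commercial precursor. The target has no stereocentre and no stereogenic double bond, so no step has to set configuration.

Step 1
Reactants: 1 comenic acid (5-hydroxy-4-oxo-4H-pyran-2-carboxylic acid); 2 bromine
Product: 3 6-bromo-5-hydroxy-4-oxo-4H-pyran-2-carboxylic acid
Conditions: Br2 (1.05 equiv), H2O, rt
Reagents that add atoms: bromine, BrBr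
Why: Electrophilic substitution of the enolised 3-hydroxy-4-pyranone, in which the hydroxyl group activates only the ortho carbon C6, while C3 is not conjugated with it and is deactivated by the carboxyl group, so that a single monobromide should form.

Step 2
Reactants: 3 6-bromo-5-hydroxy-4-oxo-4H-pyran-2-carboxylic acid; 4 chloromethyl methyl ether
Product: 5 methoxymethyl 6-bromo-5-(methoxymethoxy)-4-oxo-4H-pyran-2-carboxylate
Conditions: MeOCH2Cl (2.5 equiv), i-Pr2NEt (3 equiv), CH2Cl2, 0 °C → rt
Reagents that add atoms: chloromethyl methyl ether, COCCl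
Why: Double O-alkylation (Williamson type, through the oxocarbenium ion of the chloromethyl ether) of the acidic enol and of the carboxylate, which masks the metal-chelating 3-hydroxy-4-pyranone unit before palladium is used and leaves an ester that is far easier to hydrolyse than the enol acetal.

Step 3
Reactants: 5 methoxymethyl 6-bromo-5-(methoxymethoxy)-4-oxo-4H-pyran-2-carboxylate; 6 4-methoxyphenylboronic acid
Product: 8 5-(methoxymethoxy)-6-(4-methoxyphenyl)-4-oxo-4H-pyran-2-carboxylic acid, via coupled methoxymethyl ester 7 (not isolated)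
Conditions: Pd(PPh3)4 (5 mol %), K3PO4 (3 equiv), 1,4-dioxane/H2O (10:1), 80 °C; then LiOH (aq), rt; then 1 M HCl to pH 3 at 0 °C
Reagents that add atoms: 4-methoxyphenylboronic acid, COc1ccc(B(O)O)cc1; lithium hydroxide (hydroxide oxygen of the new carboxyl group), [Li+].[OH-]
Why: Suzuki–Miyaura coupling at the C–Br bond of a 2-bromo-4-pyranone, a vinylogous acyl bromide that should undergo oxidative addition readily, followed by hydroxide cleavage (acyl substitution) of the acyloxymethyl ester, which is much more labile than the methoxymethyl enol ether.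

Step 4
Reactants: 8 5-(methoxymethoxy)-6-(4-methoxyphenyl)-4-oxo-4H-pyran-2-carboxylic acid; 9 isobutyl chloroformate; 10 diazomethane
Product: 12 6-(2-diazoacetyl)-3-(methoxymethoxy)-2-(4-methoxyphenyl)-4H-pyran-4-one, via mixed carbonic anhydride 11 (not isolated)
Conditions: i-BuOCOCl, N-methylmorpholine, THF, −15 °C; then CH2N2, Et2O, 0 °C
Reagents that add atoms: diazomethane, C=[N+]=[N-]
Why: Acylation of diazomethane by a mixed carbonic anhydride (first stage of the Arndt–Eistert sequence); the activation is free of HCl, so the acetal should survive, and diazomethane should attack the more electrophilic hetaroyl carbonyl, the carbonate leaving as isobutanol and CO2.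

Step 5
Reactants: 13 acetylene; 14 tert-butyl hydroperoxide; 15 triisopropylsilyl trifluoromethanesulfonate
Product: 18 (triisopropylsilyloxy)acetylene [(ethynyloxy)tri(propan-2-yl)silane], via lithium acetylide 16 (not isolated), via lithium ethynolate 17 (not isolated)
Conditions: acetylene (excess), n-BuLi, THF, −78 °C; LiOOt-Bu (from t-BuOOH and LiN(SiMe3)2, THF, −78 °C), −78 → 0 °C; i-Pr3SiOTf, −78 °C → rt; pentane extraction, distillation
Reagents that add atoms: tert-butyl hydroperoxide, CC(C)(C)OO; triisopropylsilyl trifluoromethanesulfonate, CC(C)[Si](OS(=O)(=O)C(F)(F)F)(C(C)C)C(C)C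
Why: Oxidation of a lithium acetylide by the oxenoid lithium tert-butyl peroxide to the lithium ynolate (electrophilic oxygen transfer with loss of tert-butoxide), which the bulky silyl triflate should silylate on oxygen and not on carbon, as is known for substituted lithium acetylides.

Step 6
Reactants: 12 6-(2-diazoacetyl)-3-(methoxymethoxy)-2-(4-methoxyphenyl)-4H-pyran-4-one; 18 (triisopropylsilyloxy)acetylene
Product: 23 5-hydroxy-3-(methoxymethoxy)-2-(4-methoxyphenyl)-7-[(triisopropylsilyl)oxy]-4H-chromen-4-one, via hetarylketene 19 (not isolated), via siloxycyclobutenone 20 (not isolated), via dienylketene 21 (not isolated), via cyclohexadienone 22 (not isolated)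
Conditions: 18 (2 equiv), ClCH2CH2Cl, hν (blue LEDs, 440 nm), rt; then 80 °C
Reagents that add atoms: (triisopropylsilyloxy)acetylene (compound 18), C#CO[Si](C(C)C)(C(C)C)C(C)C
Why: Visible light, absorbed by the diazo ketone but not by the 4-pyranone or by the product, triggers a Wolff rearrangement of 12 to hetarylketene 19, which adds the electron-rich ynol ether 18 in a [2+2] cycloaddition whose orientation is fixed by the polarisation of both partners (the unsubstituted, nucleophilic alkyne carbon bonds to the ketene carbonyl carbon) and gives cyclobutenone 20. On heating, 20 opens in a 4π-electrocyclic reaction to dienylketene 21, which closes ring A by a thermal, disrotatory 6π-electrocyclisation onto the C5=C6 bond of the pyranone (cyclohexadienone 22) and tautomerises to the phenol 23. The closest known reaction type is the Danheiser benzannulation of aryl, heteroaryl and alkenyl α-diazo ketones with siloxyalkynes. Rings closed: the transient four-membered ring by [2+2] cycloaddition and the six-membered ring A by 6π-electrocyclisation; the single stereocentres of 20 and 22 are formed as racemates and disappear on aromatisation, so nothing has to be controlled. The step needs two selectivities: the orientation of the cycloaddition, which places the silyloxy group at C7 (chromone numbering), meta to the new 5-hydroxyl group that derives from the ketene carbonyl, and the site of ring closure, which is secured because C5 of the pyranone is the only carbon next to the ketene-bearing C6 (the other neighbour is the ring oxygen). A 4-pyranone C=C bond has little aromatic stabilisation to lose, so it should serve as the 2π component at least as readily as the benzene and furan rings that are known to take part.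

Step 7
Reactants: 23 5-hydroxy-3-(methoxymethoxy)-2-(4-methoxyphenyl)-7-[(triisopropylsilyl)oxy]-4H-chromen-4-one; 24 prenyl bromide (1-bromo-3-methylbut-2-ene)
Product: 26 5-hydroxy-3-(methoxymethoxy)-2-(4-methoxyphenyl)-7-(3-methylbut-2-en-1-yloxy)-4H-chromen-4-one, via caesium phenoxide 25 (not isolated)
Conditions: CsF (1.2 equiv), prenyl bromide (1.3 equiv), DMF, 0 °C → rt
Reagents that add atoms: prenyl bromide, CC(C)=CCBr
Why: Fluoride-induced cleavage of the aryl silyl ether gives the caesium phenoxide at O7 only, which is alkylated in place by the allylic bromide (SN2, Williamson ether synthesis); the only free hydroxyl group, at C5, is held in a hydrogen bond to the C4 carbonyl and should not compete, and the enol oxygen at C3 is capped.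

Step 8
Reactants: 26 5-hydroxy-3-(methoxymethoxy)-2-(4-methoxyphenyl)-7-(3-methylbut-2-en-1-yloxy)-4H-chromen-4-one
Product: 27 3,5-dihydroxy-2-(4-methoxyphenyl)-7-(3-methylbut-2-en-1-yloxy)-4H-chromen-4-one (target)
Conditions: HCl (0.5 M in MeOH), THF, 0 °C → rt
Reagents that add atoms: none
Why: Acid-catalysed acetal exchange with methanol, in which the methoxymethyl enol ether at C3 should ionise far more easily than the aryl prenyl ether, so that brief exposure to dilute acid frees the 3-hydroxyl group and leaves the 7-O-prenyl group in place.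

## Compound list

1 | comenic acid (5-hydroxy-4-oxo-4H-pyran-2-carboxylic acid) | O=C(O)c1cc(=O)c(O)co1 | starting material
2 | bromine | BrBr | starting material
3 | 6-bromo-5-hydroxy-4-oxo-4H-pyran-2-carboxylic acid | O=C(O)c1cc(=O)c(O)c(Br)o1 | intermediate
4 | chloromethyl methyl ether | COCCl | starting material
5 | methoxymethyl 6-bromo-5-(methoxymethoxy)-4-oxo-4H-pyran-2-carboxylate | COCOC(=O)c1cc(=O)c(OCOC)c(Br)o1 | intermediate
6 | 4-methoxyphenylboronic acid | COc1ccc(B(O)O)cc1 | starting material
7 | methoxymethyl 5-(methoxymethoxy)-6-(4-methoxyphenyl)-4-oxo-4H-pyran-2-carboxylate (not isolated) | COCOC(=O)c1cc(=O)c(OCOC)c(-c2ccc(OC)cc2)o1 | intermediate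
8 | 5-(methoxymethoxy)-6-(4-methoxyphenyl)-4-oxo-4H-pyran-2-carboxylic acid | COCOc1c(-c2ccc(OC)cc2)oc(C(=O)O)cc1=O | intermediate
9 | isobutyl chloroformate | CC(C)COC(Cl)=O | starting material
10 | diazomethane | C=[N+]=[N-] | starting material
11 | 5-(methoxymethoxy)-6-(4-methoxyphenyl)-4-oxo-4H-pyran-2-carboxylic isobutyl carbonic anhydride (not isolated) | COCOc1c(-c2ccc(OC)cc2)oc(C(=O)OC(=O)OCC(C)C)cc1=O | intermediate
12 | 6-(2-diazoacetyl)-3-(methoxymethoxy)-2-(4-methoxyphenyl)-4H-pyran-4-one | COCOc1c(-c2ccc(OC)cc2)oc(C(=O)C=[N+]=[N-])cc1=O | intermediate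
13 | acetylene | C#C | starting material
14 | tert-butyl hydroperoxide | CC(C)(C)OO | starting material
15 | triisopropylsilyl trifluoromethanesulfonate | CC(C)[Si](OS(=O)(=O)C(F)(F)F)(C(C)C)C(C)C | starting material
16 | lithium acetylide (not isolated) | [Li+].[C-]#C | intermediate
17 | lithium ethynolate (not isolated) | [Li+].[O-]C#C | intermediate
18 | (triisopropylsilyloxy)acetylene [(ethynyloxy)tri(propan-2-yl)silane] | C#CO[Si](C(C)C)(C(C)C)C(C)C | intermediate
19 | 2-[5-(methoxymethoxy)-6-(4-methoxyphenyl)-4-oxo-4H-pyran-2-yl]ethen-1-one (hetarylketene, not isolated) | COCOc1c(-c2ccc(OC)cc2)oc(C=C=O)cc1=O | intermediate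
20 | 4-[5-(methoxymethoxy)-6-(4-methoxyphenyl)-4-oxo-4H-pyran-2-yl]-3-[(triisopropylsilyl)oxy]cyclobut-2-en-1-one (racemic, not isolated) | COCOc1c(-c2ccc(OC)cc2)oc(C2C(=O)C=C2O[Si](C(C)C)(C(C)C)C(C)C)cc1=O | intermediate
21 | (3E)-4-[5-(methoxymethoxy)-6-(4-methoxyphenyl)-4-oxo-4H-pyran-2-yl]-3-[(triisopropylsilyl)oxy]buta-1,3-dien-1-one (ketene carbon and pyranone ring cis, not isolated) | O=C=C/C(O[Si](C(C)C)(C(C)C)C(C)C)=C\c1cc(=O)c(OCOC)c(-c2ccc(OC)cc2)o1 | intermediate
22 | 3-(methoxymethoxy)-2-(4-methoxyphenyl)-7-[(triisopropylsilyl)oxy]-4aH-chromene-4,5-dione (racemic, not isolated) | O=C1C=C(O[Si](C(C)C)(C(C)C)C(C)C)C=C2OC(-c3ccc(OC)cc3)=C(OCOC)C(=O)C12 | intermediate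
23 | 5-hydroxy-3-(methoxymethoxy)-2-(4-methoxyphenyl)-7-[(triisopropylsilyl)oxy]-4H-chromen-4-one | COCOc1c(-c2ccc(OC)cc2)oc2cc(O[Si](C(C)C)(C(C)C)C(C)C)cc(O)c2c1=O | intermediate
24 | prenyl bromide (1-bromo-3-methylbut-2-ene) | CC(C)=CCBr | starting material
25 | caesium 5-hydroxy-3-(methoxymethoxy)-2-(4-methoxyphenyl)-4-oxo-4H-chromen-7-olate (not isolated) | [Cs+].COCOc1c(-c2ccc(OC)cc2)oc2cc([O-])cc(O)c2c1=O | intermediate
26 | 5-hydroxy-3-(methoxymethoxy)-2-(4-methoxyphenyl)-7-(3-methylbut-2-en-1-yloxy)-4H-chromen-4-one | COCOc1c(-c2ccc(OC)cc2)oc2cc(OCC=C(C)C)cc(O)c2c1=O | intermediate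
27 | 3,5-dihydroxy-2-(4-methoxyphenyl)-7-(3-methylbut-2-en-1-yloxy)-4H-chromen-4-one (achiral) | COc1ccc(-c2oc3cc(OCC=C(C)C)cc(O)c3c(=O)c2O)cc1 | target

Total step count: 8. Longest linear sequence: 7 steps (steps 1–4 and 6–8); step 5 is a one-step side branch.

The three steps most likely to fail:

Step 6. The light-induced Wolff rearrangement may be inefficient, because carbene side reactions or ketene dimerisation may outrun the cycloaddition, or the pyranone may be degraded under irradiation. The fallback generates the same ketene in the dark. It sets out from 12: a silver-catalysed Wolff rearrangement in aqueous THF (silver benzoate, AgO2CPh, with Et3N) would give the homologous acid, [5-(methoxymethoxy)-6-(4-methoxyphenyl)-4-oxo-4H-pyran-2-yl]acetic acid F1. Neutral activation with 1-chloro-N,N,2-trimethylpropenylamine would give [5-(methoxymethoxy)-6-(4-methoxyphenyl)-4-oxo-4H-pyran-2-yl]acetyl chloride F2. Dehydrochlorination of F2 with Et3N at rt in the presence of 18 would form ketene 19, and the route would be rejoined at cyclobutenone 20, which would be heated to 23 as in step 6.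

Step 5. Monolithium acetylide may disproportionate before it is oxidised, or the ynolate may be silylated on carbon. The fallback builds the ynol ether by elimination instead of oxidation. It sets out from 15: commercial bromoacetaldehyde diethyl acetal would be hydrolysed to bromoacetaldehyde F3, and 15 with Et3N would convert F3 into the silyl enol ether (Z)-(2-bromoethenyloxy)triisopropylsilane F4. Anti elimination of HBr from F4 with LiN(i-Pr)2 (1.1 equiv, THF, −78 °C) would give 18, where the route is rejoined.

Step 8. The prenyl group may be lost or may migrate by acid-induced ionisation of the allylic ether while the acetal is cleaved. The fallback reverses the order so that acid never meets the prenyl ether. It sets out from 23: the acetal would be removed first (HCl, MeOH) to give 3,5-dihydroxy-2-(4-methoxyphenyl)-7-[(triisopropylsilyl)oxy]-4H-chromen-4-one F5. CsF (1.0 equiv) in DMF would then set free caesium 3,5-dihydroxy-2-(4-methoxyphenyl)-4-oxo-4H-chromen-7-olate F6, the least basic and therefore the predominant anion, and prenyl bromide 24 (1.0 equiv) would alkylate it at O7 to give the target 27 directly.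

Further compounds

F1 | step 6 | [5-(methoxymethoxy)-6-(4-methoxyphenyl)-4-oxo-4H-pyran-2-yl]acetic acid | COCOc1c(-c2ccc(OC)cc2)oc(CC(=O)O)cc1=O
F2 | step 6 | [5-(methoxymethoxy)-6-(4-methoxyphenyl)-4-oxo-4H-pyran-2-yl]acetyl chloride | COCOc1c(-c2ccc(OC)cc2)oc(CC(=O)Cl)cc1=O
F3 | step 5 | bromoacetaldehyde | O=CCBr
F4 | step 5 | (Z)-(2-bromoethenyloxy)triisopropylsilane | Br/C=C\O[Si](C(C)C)(C(C)C)C(C)C
F5 | step 8 | 3,5-dihydroxy-2-(4-methoxyphenyl)-7-[(triisopropylsilyl)oxy]-4H-chromen-4-one | COc1ccc(-c2oc3cc(O[Si](C(C)C)(C(C)C)C(C)C)cc(O)c3c(=O)c2O)cc1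
F6 | step 8 | caesium 3,5-dihydroxy-2-(4-methoxyphenyl)-4-oxo-4H-chromen-7-olate | [Cs+].COc1ccc(-c2oc3cc([O-])cc(O)c3c(=O)c2O)cc1
A1 | direct plan | 2,4,6-trihydroxybenzaldehyde | O=Cc1c(O)cc(O)cc1O
A2 | direct plan | 2,6-dihydroxy-4-(3-methylbut-2-en-1-yloxy)benzaldehyde | O=Cc1c(O)cc(OCC=C(C)C)cc1O
A3 | direct plan | 4-methoxyphenylglyoxal | COc1ccc(cc1)C(=O)C=O
A4 | direct plan | 1-[2,6-dihydroxy-4-(3-methylbut-2-en-1-yloxy)phenyl]-2-hydroxy-3-(4-methoxyphenyl)propane-1,3-dione (racemic) | COc1ccc(cc1)C(=O)C(O)C(=O)c1c(O)cc(OCC=C(C)C)cc1O
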